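**Retrosynthetic overview**
- Bulbocodin C ⇐ global O-debenzylation of a tetrabenzyl ether; the OMe ⇐ O-methylation of a phenol flanked by both 4-(benzyloxy)benzyl groups.
- That phenol (ring A) ⇐ base isomerisation of a 6-arylidene-3-benzyloxycyclohex-2-enone ⇐ α′-aldol condensation of the vinylogous benzyl ester with 4-(benzyloxy)benzaldehyde.
- The benzyl group between the two oxygens ⇐ Knoevenagel condensation/transfer hydrogenation of a 5-substituted cyclohexane-1,3-dione with the same aldehyde.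
- The dione ring (future ring A, the only ring that is built) ⇐ intermolecular Michael addition of dimethyl malonate to an (E)-enone, then intramolecular Claisen closure and decarboxylation.
- The enone ⇐ Wittig olefination of 3-[3-(benzyloxy)phenyl]propanal ⇐ 3-(3-hydroxyphenyl)propanoic acid; the three outer benzene rings are bought intact.

Assumption: the target has no stereocentre and is achiral, so the structure as drawn is the only stereoisomer; stereocentres and alkene geometries of intermediates are racemic or transient and are erased on aromatisation.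

**Route**

Step 1
Reactants: 1 3-(3-hydroxyphenyl)propanoic acid
Product: 2 benzyl 3-[3-(benzyloxy)phenyl]propanoate
Conditions: BnBr (2.4 equiv), K2CO3 (3 equiv), DMF, 60 °C
Reagents that add atoms: benzyl bromide, BrCc1ccccc1
Why: Williamson-type SN2 O-alkylation of both the phenoxide and the carboxylate masks the phenol as a hydrogenolysable benzyl ether and turns the acid into a reducible ester.

Step 2
Reactants: 2 benzyl 3-[3-(benzyloxy)phenyl]propanoate
Product: 3 3-[3-(benzyloxy)phenyl]propan-1-ol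
Conditions: LiAlH4 (1.2 equiv), THF, 0 °C to rt; aqueous NaOH work-up
Reagents that add atoms: none
Why: LiAlH4 reduction of the ester gives the primary alcohol, and the aryl benzyl ether is inert to hydride.

Step 3
Reactants: 3 3-[3-(benzyloxy)phenyl]propan-1-ol
Product: 4 3-[3-(benzyloxy)phenyl]propanal
Conditions: (2,2,6,6-tetramethylpiperidin-1-yl)oxyl (TEMPO, 10 mol%), PhI(OAc)2 (1.1 equiv), CH2Cl2, rt
Reagents that add atoms: none
Why: the oxoammonium-mediated TEMPO/PhI(OAc)2 oxidation stops cleanly at the aldehyde.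

Step 4
Reactants: 4 3-[3-(benzyloxy)phenyl]propanal; 5 1-(triphenyl-λ5-phosphanylidene)propan-2-one
Product: 6 (3E)-6-[3-(benzyloxy)phenyl]hex-3-en-2-one
Conditions: toluene, 80 °C
Reagents that add atoms: none
Why: Wittig olefination with a stabilised ylide gives the (E)-enone selectively; the geometry is of no later consequence.

Step 5
Reactants: 6 (3E)-6-[3-(benzyloxy)phenyl]hex-3-en-2-one; 7 dimethyl malonate
Product: 9 methyl 6-{2-[3-(benzyloxy)phenyl]ethyl}-2,4-dioxocyclohexane-1-carboxylate, via Michael adduct 8 (not isolated)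
Conditions: NaOMe (1.2 equiv), MeOH, reflux; then 1 M HCl, 0 °C
Reagents that add atoms: none
Why: intermolecular Michael addition of the malonate anion to the enone is followed by intramolecular Claisen (Dieckmann) attack of the methyl-ketone enolate on an ester, driven by the stabilised β-diketone enolate; the two new stereocentres are racemic and are erased later.

Step 6
Reactants: 9 methyl 6-{2-[3-(benzyloxy)phenyl]ethyl}-2,4-dioxocyclohexane-1-carboxylate
Product: 11 5-{2-[3-(benzyloxy)phenyl]ethyl}cyclohexane-1,3-dione, via keto acid 10 (not isolated)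
Conditions: 2 M aq NaOH, reflux; then conc. HCl to pH 1, 80 °C
Reagents that add atoms: none
Why: saponification followed by decarboxylation of the β-keto acid gives the symmetric, achiral 5-substituted dione.

Step 7
Reactants: 11 5-{2-[3-(benzyloxy)phenyl]ethyl}cyclohexane-1,3-dione; 12 4-(benzyloxy)benzaldehyde
Product: 14 2-[4-(benzyloxy)benzyl]-5-{2-[3-(benzyloxy)phenyl]ethyl}cyclohexane-1,3-dione, via Knoevenagel alkylidene dione 13 (not isolated)
Conditions: Hantzsch ester (diethyl 2,6-dimethyl-1,4-dihydropyridine-3,5-dicarboxylate, 1.1 equiv), L-proline (20 mol%), CH2Cl2, rt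
Reagents that add atoms: none
Why: proline-catalysed Knoevenagel condensation and immediate conjugate transfer hydrogenation (three-component reductive alkylation) give clean C2-monobenzylation, because the reactive alkylidene dione is reduced before it can take up a second dione.

Step 8
Reactants: 14 2-[4-(benzyloxy)benzyl]-5-{2-[3-(benzyloxy)phenyl]ethyl}cyclohexane-1,3-dione
Product: 15 3-(benzyloxy)-2-[4-(benzyloxy)benzyl]-5-{2-[3-(benzyloxy)phenyl]ethyl}cyclohex-2-en-1-one
Conditions: BnOH (3 equiv), TsOH·H2O (5 mol%), toluene, reflux, Dean–Stark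
Reagents that add atoms: benzyl alcohol, OCc1ccccc1
Why: acid-catalysed enol etherification with azeotropic removal of water gives the vinylogous benzyl ester, and because 14 is symmetric only one constitutional isomer (racemic at C5) can form.

Step 9
Reactants: 15 3-(benzyloxy)-2-[4-(benzyloxy)benzyl]-5-{2-[3-(benzyloxy)phenyl]ethyl}cyclohex-2-en-1-one; 12 4-(benzyloxy)benzaldehyde
Product: 16 3-(benzyloxy)-2-[4-(benzyloxy)benzyl]-6-{[4-(benzyloxy)phenyl](hydroxy)methyl}-5-{2-[3-(benzyloxy)phenyl]ethyl}cyclohex-2-en-1-one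
Conditions: LiN(iPr)2 (1.15 equiv), THF, −78 °C; then 12 (1.2 equiv), −78 °C; AcOH quench at −78 °C
Reagents that add atoms: none
Why: kinetic deprotonation of a β-alkoxy enone occurs at the α′ carbon C6 and not at the γ carbon C4 (Stork–Danheiser regiochemistry), so the aldol addition places the second aryl carbon next to the ketone and the side chain; the diastereomer mixture is inconsequential.

Step 10
Reactants: 16 3-(benzyloxy)-2-[4-(benzyloxy)benzyl]-6-{[4-(benzyloxy)phenyl](hydroxy)methyl}-5-{2-[3-(benzyloxy)phenyl]ethyl}cyclohex-2-en-1-one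
Product: 18 (6E)-3-(benzyloxy)-2-[4-(benzyloxy)benzyl]-6-[4-(benzyloxy)benzylidene]-5-{2-[3-(benzyloxy)phenyl]ethyl}cyclohex-2-en-1-one, via mesylate 17 (not isolated)
Conditions: MsCl (1.2 equiv), Et3N (2.5 equiv), CH2Cl2, 0 °C; then DBU (3 equiv), 0 °C to rt
Reagents that add atoms: none
Why: mesylation and E1cB elimination complete the aldol condensation to the cross-conjugated arylidene dienone, which is an isomer of the wanted phenol.

Step 11
Reactants: 18 (6E)-3-(benzyloxy)-2-[4-(benzyloxy)benzyl]-6-[4-(benzyloxy)benzylidene]-5-{2-[3-(benzyloxy)phenyl]ethyl}cyclohex-2-en-1-one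
Product: 19 3-(benzyloxy)-2,6-bis[4-(benzyloxy)benzyl]-5-{2-[3-(benzyloxy)phenyl]ethyl}phenol
Conditions: KOt-Bu (2 equiv), degassed DMSO, rt, argon; then 1 M HCl
Reagents that add atoms: none
Why: base-mediated prototropic isomerisation (isoaromatisation) moves the exocyclic double bond into the ring and is driven irreversibly by aromaticity and phenoxide formation; it removes every stereocentre.

Step 12
Reactants: 19 3-(benzyloxy)-2,6-bis[4-(benzyloxy)benzyl]-5-{2-[3-(benzyloxy)phenyl]ethyl}phenol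
Product: 20 1-(benzyloxy)-2,4-bis[4-(benzyloxy)benzyl]-5-{2-[3-(benzyloxy)phenyl]ethyl}-3-methoxybenzene
Conditions: MeI (3 equiv), K2CO3 (3 equiv), DMF, 40 °C
Reagents that add atoms: iodomethane, CI
Why: Williamson methylation of the only free phenol fixes the methoxy group between the two benzyl substituents, while the other ring-A oxygen stays masked as its benzyl ether.

Step 13
Reactants: 20 1-(benzyloxy)-2,4-bis[4-(benzyloxy)benzyl]-5-{2-[3-(benzyloxy)phenyl]ethyl}-3-methoxybenzene
Product: 21 Bulbocodin C, 2,4-bis(4-hydroxybenzyl)-5-[2-(3-hydroxyphenyl)ethyl]-3-methoxyphenol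
Conditions: H2 (1 atm), Pd/C (10 wt% Pd), EtOAc/MeOH 1:1, rt
Reagents that add atoms: none
Why: catalytic hydrogenolysis cleaves all four aryl benzyl ethers, while the methyl ether and the diarylmethane and bibenzyl C–C bonds are untouched.

**Compound list**
1 | 3-(3-hydroxyphenyl)propanoic acid | OC(=O)CCc1cccc(O)c1 | starting material
2 | benzyl 3-[3-(benzyloxy)phenyl]propanoate | O=C(CCc1cccc(OCc2ccccc2)c1)OCc1ccccc1 | intermediate
3 | 3-[3-(benzyloxy)phenyl]propan-1-ol | OCCCc1cccc(OCc2ccccc2)c1 | intermediate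
4 | 3-[3-(benzyloxy)phenyl]propanal | O=CCCc1cccc(OCc2ccccc2)c1 | intermediate
5 | 1-(triphenyl-λ5-phosphanylidene)propan-2-one (acetonylidene ylide) | CC(=O)C=P(c1ccccc1)(c1ccccc1)c1ccccc1 | starting material
6 | (3E)-6-[3-(benzyloxy)phenyl]hex-3-en-2-one | CC(=O)/C=C/CCc1cccc(OCc2ccccc2)c1 | intermediate
7 | dimethyl malonate | COC(=O)CC(=O)OC | starting material
8 | dimethyl 2-{1-[3-(benzyloxy)phenyl]-5-oxohexan-3-yl}propanedioate, racemic Michael adduct, not isolated | CC(=O)CC(CCc1cccc(OCc2ccccc2)c1)C(C(=O)OC)C(=O)OC | intermediate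
9 | methyl 6-{2-[3-(benzyloxy)phenyl]ethyl}-2,4-dioxocyclohexane-1-carboxylate, racemic, enolised | COC(=O)C1C(=O)CC(=O)CC1CCc1cccc(OCc2ccccc2)c1 | intermediate
10 | 6-{2-[3-(benzyloxy)phenyl]ethyl}-2,4-dioxocyclohexane-1-carboxylic acid, racemic, not isolated | OC(=O)C1C(=O)CC(=O)CC1CCc1cccc(OCc2ccccc2)c1 | intermediate
11 | 5-{2-[3-(benzyloxy)phenyl]ethyl}cyclohexane-1,3-dione, achiral | O=C1CC(=O)CC(CCc2cccc(OCc3ccccc3)c2)C1 | intermediate
12 | 4-(benzyloxy)benzaldehyde | O=Cc1ccc(OCc2ccccc2)cc1 | starting material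
13 | 2-[4-(benzyloxy)benzylidene]-5-{2-[3-(benzyloxy)phenyl]ethyl}cyclohexane-1,3-dione, not isolated | O=C1CC(CCc2cccc(OCc3ccccc3)c2)CC(=O)C1=Cc1ccc(OCc2ccccc2)cc1 | intermediate
14 | 2-[4-(benzyloxy)benzyl]-5-{2-[3-(benzyloxy)phenyl]ethyl}cyclohexane-1,3-dione, enolised | O=C1CC(CCc2cccc(OCc3ccccc3)c2)CC(=O)C1Cc1ccc(OCc2ccccc2)cc1 | intermediate
15 | 3-(benzyloxy)-2-[4-(benzyloxy)benzyl]-5-{2-[3-(benzyloxy)phenyl]ethyl}cyclohex-2-en-1-one, racemic | O=C1CC(CCc2cccc(OCc3ccccc3)c2)CC(OCc2ccccc2)=C1Cc1ccc(OCc2ccccc2)cc1 | intermediate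
16 | 3-(benzyloxy)-2-[4-(benzyloxy)benzyl]-6-{[4-(benzyloxy)phenyl](hydroxy)methyl}-5-{2-[3-(benzyloxy)phenyl]ethyl}cyclohex-2-en-1-one, racemic diastereomer mixture | O=C1C(C(O)c2ccc(OCc3ccccc3)cc2)C(CCc2cccc(OCc3ccccc3)c2)CC(OCc2ccccc2)=C1Cc1ccc(OCc2ccccc2)cc1 | intermediate
17 | methanesulfonate of 16, not isolated | O=C1C(C(OS(C)(=O)=O)c2ccc(OCc3ccccc3)cc2)C(CCc2cccc(OCc3ccccc3)c2)CC(OCc2ccccc2)=C1Cc1ccc(OCc2ccccc2)cc1 | intermediate
18 | (6E)-3-(benzyloxy)-2-[4-(benzyloxy)benzyl]-6-[4-(benzyloxy)benzylidene]-5-{2-[3-(benzyloxy)phenyl]ethyl}cyclohex-2-en-1-one, racemic | O=C1/C(=C/c2ccc(OCc3ccccc3)cc2)C(CCc2cccc(OCc3ccccc3)c2)CC(OCc2ccccc2)=C1Cc1ccc(OCc2ccccc2)cc1 | intermediate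
19 | 3-(benzyloxy)-2,6-bis[4-(benzyloxy)benzyl]-5-{2-[3-(benzyloxy)phenyl]ethyl}phenol | Oc1c(Cc2ccc(OCc3ccccc3)cc2)c(OCc2ccccc2)cc(CCc2cccc(OCc3ccccc3)c2)c1Cc1ccc(OCc2ccccc2)cc1 | intermediate
20 | 1-(benzyloxy)-2,4-bis[4-(benzyloxy)benzyl]-5-{2-[3-(benzyloxy)phenyl]ethyl}-3-methoxybenzene | COc1c(Cc2ccc(OCc3ccccc3)cc2)c(OCc2ccccc2)cc(CCc2cccc(OCc3ccccc3)c2)c1Cc1ccc(OCc2ccccc2)cc1 | intermediate
21 | Bulbocodin C, 2,4-bis(4-hydroxybenzyl)-5-[2-(3-hydroxyphenyl)ethyl]-3-methoxyphenol, achiral | COc1c(Cc2ccc(O)cc2)c(O)cc(CCc2cccc(O)c2)c1Cc1ccc(O)cc1 | target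

**Step count and risks**
Total step count: 13. Longest linear sequence: 13 steps (1 to 21); compounds 5, 7 and 12 are bought and enter directly.

Steps most likely to fail:

Step 8 (enol etherification of the hindered 2-substituted dione may be slow, and hot acid with BnOH may give dibenzyl ether or benzyl transfer). The fallback sets out from 14 and comes back at 15. Dione 14 is treated with (COCl)2 and catalytic N,N-dimethylformamide in CH2Cl2 to give the vinylogous acid chloride 2-[4-(benzyloxy)benzyl]-5-{2-[3-(benzyloxy)phenyl]ethyl}-3-chlorocyclohex-2-en-1-one F1. Addition–elimination with NaOCH2Ph (from BnOH and NaH) in THF at 0 °C then delivers 15 without any acid.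

Step 9 (the lithium aldol at the hindered α′ carbon may stall or revert by retro-aldol). The fallback sets out from 15 and comes back at 16. Enone 15 is deprotonated with LiN(iPr)2 and trapped with Me3SiCl in THF at −78 °C to give the kinetic silyl dienol ether {[5-(benzyloxy)-6-[4-(benzyloxy)benzyl]-3-{2-[3-(benzyloxy)phenyl]ethyl}cyclohexa-1,5-dien-1-yl]oxy}trimethylsilane F2. A Mukaiyama aldol addition of F2 to aldehyde 12 with BF3·OEt2 in CH2Cl2 at −78 °C, which is not reversible under the reaction conditions, gives 16 after aqueous work-up.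

Step 11 (the isoaromatisation may be incomplete or be accompanied by conjugate addition to the arylidene enone). The fallback sets out from 15 and comes back at 19, bypassing 16 and 18. The α′-enolate of 15 (LiN(iPr)2, THF, −78 °C) is alkylated with purchased 4-(benzyloxy)benzyl bromide (BrCc1ccc(OCc2ccccc2)cc1) to give 3-(benzyloxy)-2,6-bis[4-(benzyloxy)benzyl]-5-{2-[3-(benzyloxy)phenyl]ethyl}cyclohex-2-en-1-one F3. This is dehydrogenated with Pd(O2CCF3)2 (5 mol%), 2-(dimethylamino)pyridine (10 mol%), TsOH·H2O (20 mol%) and O2 (1 atm) in DMSO at 80 °C, and the resulting dienone tautomerises to phenol 19.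

**Further compounds**
F1 | step 8 | 2-[4-(benzyloxy)benzyl]-5-{2-[3-(benzyloxy)phenyl]ethyl}-3-chlorocyclohex-2-en-1-one, racemic | O=C1CC(CCc2cccc(OCc3ccccc3)c2)CC(Cl)=C1Cc1ccc(OCc2ccccc2)cc1
F2 | step 9 | {[5-(benzyloxy)-6-[4-(benzyloxy)benzyl]-3-{2-[3-(benzyloxy)phenyl]ethyl}cyclohexa-1,5-dien-1-yl]oxy}trimethylsilane, racemic | C[Si](C)(C)OC1=CC(CCc2cccc(OCc3ccccc3)c2)CC(OCc2ccccc2)=C1Cc1ccc(OCc2ccccc2)cc1
F3 | step 11 | 3-(benzyloxy)-2,6-bis[4-(benzyloxy)benzyl]-5-{2-[3-(benzyloxy)phenyl]ethyl}cyclohex-2-en-1-one, racemic diastereomer mixture | O=C1C(Cc2ccc(OCc3ccccc3)cc2)C(CCc2cccc(OCc3ccccc3)c2)CC(OCc2ccccc2)=C1Cc1ccc(OCc2ccccc2)cc1
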